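If you count each part of D charged, the limiting reagent, as standing in one ledger entry at any moment (still D, G, or past G), then Sunday's readings are the place to start, since the flask asked about is Sunday's flask followed further.

the same everywhere: D 0.020 M (fed, over 25 h); E 0.01 mol%

|  | remark | time |
|---|---|---|
| Sunday's | the very flask that is asked about, followed so far |  |
| flask |  | 15 d |

Sunday's run (percent of the D charged): time / d: G / % = 0.833: 5.3; 1.25: 15.8; 2.08: 32.4; 3.00: 39.7; 5.00: 33.2

(each reading ± 0.5 percentage points)

* the moment within 15 d at which there is most G
* the amount of G, in percent of the D charged, at that time
* the first time at which G reaches 28%, in the same percent, in d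

- the analysis behind the earlier runs scatters by 0.5 percentage points, standard deviation
- percentages count the whole charge, also what has not yet gone in

Sunday's feed ends at 25 h, so by the reading at 3.00 d the whole charge is in, and the reading of 33.2% at 5.00 d shows the G entry lower than at 3.00 d.

My reckoning treats the top of G as a correction to a known case. In a plain chain from D through G to something further, both steps first order, D present from the start and the two rate constants equal, G tops out at 36.8% of the charge, and near that case the top grows as the square root of the ratio of the constants. Sunday's highest reading, 39.7% with its scatter of 0.5 percentage points, lies 2.9 points above that, so you square the ratio of the two and get 1.16: this is the pace ratio, the constant for making G over the constant for losing it. At the top of such a chain, making equals losing, so my reckoning puts the D entry at G divided by the pace ratio, 34.1%, and 26.2% past G.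

The forecast puts the top at 3.3 d (2.9 d to 3.8 d) with 40.3% of G (39.5% to 41.5%), and the first passage of 28.0% at 1.81 d (1.74 d to 1.88 d), on the ground that “this is reading its own curve, not scaling to new conditions”.

The flask gives its top at 3.10 d with 39.6% of G, and passes 28.0% at 1.76 d, each inside the forecast's range.

    D + Z → G + Z, rate k1*[D]^1.5*[Z]/(1 + ([D]/Kh1)^1.5) (48.0 mM, k = 6100 /M^1.5/min)
    E → Z (k = 1.50 × 10⁻⁴ /min)
    G ⇌ Q (K = 3.10, k = 4.10 × 10⁻⁴ /min)

In this flask at the best time, 3.10 d, D stands at 27.9% and Q, the entry past G, at 32.5%, so the pace ratio put 6.2 points too much in the D entry.

On the neighbour flask with 0.017 mol% of E instead of 0.01 mol%, a pace ratio raised in step with the loading gives a top of 51.8%. The computed top there is 45.4%, higher than this flask's but lower than the reckoning.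

The data are simulated for substances that don't exist, noise included.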